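**Plan**
- Retrosynthetic cuts, in order: the six O–benzyl bonds; the C3–H bond (carbinol back to the flavan-3-one, and that to its 3-ethoxy enol ether, a 2H-chromene); C4–C4a and O1–C2 together, which removes all of ring C; then the O7–acyl bond and the C=C bond of the enal.
- Fragments: phloroglucinol mono(tri-O-benzylgallate) acts as the C,O-bisnucleophile. (Z)-2-Ethoxy-3-[3,4,5-tris(benzyloxy)phenyl]propenal acts as the C4–C3–C2 biselectrophile (C4 = CHO, C3 already oxygenated, C2 = β-carbon bearing ring B).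
- Enabling feature: in ring A, C4a lies between the oxygen-bearing carbons C5 and C8a and para to C7–O. In the 7-O-acylated phloroglucinol, O1 and O5 are mirror-related across the C7···C4a axis, so either hydroxyl may close ring C and the other becomes the 5-OH. The gallate is therefore placed by symmetry.
- Forward order: ring A, ring B and the galloyl ring are bought. The ester is made first and the enal in three steps. Ring C then arises by carbonyl addition, ortho-quinone methide formation and oxa-6π electrocyclisation.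
- Stereochemistry: the annulation gives racemic C2. In the C3 ketone C2 is labile, and one asymmetric transfer hydrogenation with dynamic kinetic resolution sets (2R,3R). The cis relation comes from hydride delivery anti to ring B, and the absolute sense from the TsDPEN ligand.

Key step: step 5

Assumption: the sense of induction in step 7 follows the usual CH–π/steric model of arene–Ru–TsDPEN catalysts; the enantiomer of the complex that delivers the drawn configuration is fixed by experiment and the route is written for it.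
Flavan numbering (O1, C2, C3, C4, C4a, C5–C8, C8a; rings A, B, C) is used throughout.

Step 1
Reactants: 1 3,4,5-tris(benzyloxy)benzoic acid; 2 phloroglucinol
Product: 3 3,5-dihydroxyphenyl 3,4,5-tris(benzyloxy)benzoate
Conditions: DCC, DMAP (cat.), 2 (4 equiv), THF, 0 °C to rt
Reagents that add atoms: none
Why: Steglich esterification; with the triol in large excess its three equivalent hydroxyls should be acylated essentially once, and the water-soluble surplus of 2 is washed out.

Step 2
Reactants: 4 3,4,5-tris(benzyloxy)benzaldehyde; 5 ethyl ethoxyacetate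
Product: 6 ethyl (Z)-2-ethoxy-3-[3,4,5-tris(benzyloxy)phenyl]prop-2-enoate
Conditions: KOtBu, THF, −10 °C to rt
Reagents that add atoms: none
Why: Claisen-type aldol condensation and elimination of an alkoxyacetate enolate with a non-enolisable aromatic aldehyde, a known entry to α-alkoxycinnamates; the (Z)-alkene (ring B trans to the ester) is the favoured isomer, and this geometry disappears in step 5.

Step 3
Reactants: 6 ethyl (Z)-2-ethoxy-3-[3,4,5-tris(benzyloxy)phenyl]prop-2-enoate
Product: 7 (Z)-2-ethoxy-3-[3,4,5-tris(benzyloxy)phenyl]prop-2-en-1-ol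
Conditions: iBu2AlH, CH2Cl2, −78 to 0 °C; aq. potassium sodium tartrate
Reagents that add atoms: none
Why: 1,2-reduction of a conjugated ester to the allylic alcohol with diisobutylaluminium hydride leaves the enol ether, the alkene and the benzyl ethers untouched.

Step 4
Reactants: 7 (Z)-2-ethoxy-3-[3,4,5-tris(benzyloxy)phenyl]prop-2-en-1-ol
Product: 8 (Z)-2-ethoxy-3-[3,4,5-tris(benzyloxy)phenyl]prop-2-enal
Conditions: MnO2, CH2Cl2, rt
Reagents that add atoms: none
Why: allylic oxidation with activated MnO2 is neutral, selective for the allylic alcohol and stops at the aldehyde, so the acid-sensitive enol ether survives.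

Step 5
Reactants: 3 3,5-dihydroxyphenyl 3,4,5-tris(benzyloxy)benzoate; 8 (Z)-2-ethoxy-3-[3,4,5-tris(benzyloxy)phenyl]prop-2-enal
Product: 11 (±)-3-ethoxy-5-hydroxy-2-[3,4,5-tris(benzyloxy)phenyl]-2H-chromen-7-yl 3,4,5-tris(benzyloxy)benzoate, via benzodioxaborin 9 (not isolated), via ortho-quinone methide 10 (not isolated)
Conditions: PhB(OH)2 (1.1 equiv), AcOH (cat.), 3 (1.3 equiv), toluene, reflux, Dean–Stark trap
Reagents that add atoms: none
Why: The aryloxyboronate from 3 and PhB(OH)2 binds the aldehyde of 8 and delivers its carbonyl carbon through a six-membered array to the ortho carbon (C4–C4a) to give 9, which loses PhBO by retro-hetero-Diels–Alder reaction at reflux to give the vinylogous ortho-quinone methide 10, whose O=C8a–C4a=C4–C3=C2 oxatriene closes by thermal disrotatory oxa-6π electrocyclisation (O1–C2) and rearomatises ring A. The closest known reaction type is the boronic acid mediated (or amine catalysed) formal [3+3] condensation of phenols, resorcinols and phloroglucinol with α,β-unsaturated aldehydes to 2H-chromenes. Ring C is the only ring closed, and it closes in the 6π-electrocyclic mode rather than by a polar 6-endo attack, driven by recovery of the aromaticity of ring A. C2 is the only new stereocentre and forms racemic because 10 is achiral and nothing biases the sense of disrotation, which is accepted because C2 is made labile and reset in step 7. Three selectivities are needed: carbonyl rather than conjugate attack (secured by the boron template and by the 2-ethoxy donor, which lowers the electrophilicity of the β-carbon); attack between the two hydroxyls rather than next to the ester (both hydroxyls template the same carbon, C6 and C8 are shielded and inductively deactivated by the aroyloxy group, and 5-substituted resorcinols are known to annulate between their hydroxyls); and a single annulation (slight excess of 3). Since the two hydroxyls of 3 are mirror-related, either may become O1 and one constitution results.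

Step 6
Reactants: 11 (±)-3-ethoxy-5-hydroxy-2-[3,4,5-tris(benzyloxy)phenyl]-2H-chromen-7-yl 3,4,5-tris(benzyloxy)benzoate
Product: 12 (±)-5-hydroxy-3-oxo-2-[3,4,5-tris(benzyloxy)phenyl]chroman-7-yl 3,4,5-tris(benzyloxy)benzoate
Conditions: 1 M aq. HCl, THF, 0 °C to rt, Ar
Reagents that add atoms: water (SMILES: O)
Why: acid hydrolysis of an enol ether (protonation at C4, addition of water to the C3 oxocarbenium ion, loss of ethanol), as known for 2-alkoxydihydronaphthalenes giving 2-tetralones and 3-alkoxyflavenes giving flavan-3-ones; the aryl ester and benzyl ethers tolerate dilute acid at room temperature.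

Step 7
Reactants: 12 (±)-5-hydroxy-3-oxo-2-[3,4,5-tris(benzyloxy)phenyl]chroman-7-yl 3,4,5-tris(benzyloxy)benzoate
Product: 13 (2R,3R)-3,5-dihydroxy-2-[3,4,5-tris(benzyloxy)phenyl]chroman-7-yl 3,4,5-tris(benzyloxy)benzoate
Conditions: RuCl(TsDPEN)(p-cymene) (2 mol %; the enantiomer that gives the (2R,3R)-alcohol), HCO2H–Et3N (5:2), EtOAc, 30 °C, Ar
Reagents that add atoms: none
Why: Proposed new method: the closest known reaction type is the Noyori–Ikariya asymmetric transfer hydrogenation with dynamic kinetic resolution of configurationally labile α-substituted cyclic ketones (2-substituted tetralones, 3-arylchroman-4-ones, cyclic β-keto esters), which has not been shown on 2-arylchroman-3-ones. Et3N should racemise C2 through the C2=C3 enol because C2–H is at once benzylic, α-aryloxy and α-keto. The outer-sphere Ru–H/N–H hydride transfer should come anti to ring B (the bias that makes bulky hydrides give 2,3-cis-flavan-3-ols from flavan-3-ones), so each ketone enantiomer offers only one face. The chosen enantiomer of the catalyst should place the flat benzo-fused C4 side under its η6-arene and the branched C2 side away from it, reduce the (2R)-ketone faster and so funnel the racemate into the (2R,3R)-alcohol. The formic acid medium leaves the aryl ester, the phenol and the benzyl ethers intact.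

Step 8
Reactants: 13 (2R,3R)-3,5-dihydroxy-2-[3,4,5-tris(benzyloxy)phenyl]chroman-7-yl 3,4,5-tris(benzyloxy)benzoate
Product: 14 (−)-epigallocatechin 7-O-gallate
Conditions: H2 (1 atm), Pd(OH)2/C, THF–MeOH, rt
Reagents that add atoms: none
Why: global hydrogenolysis of six aryl benzyl ethers under neutral conditions is standard for benzylated catechin gallates; it touches no stereocentre and leaves the phenolic ester alone.

**Compound list**
1 | 3,4,5-tris(benzyloxy)benzoic acid | O=C(O)c1cc(OCc2ccccc2)c(OCc2ccccc2)c(OCc2ccccc2)c1 | starting material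
2 | phloroglucinol (benzene-1,3,5-triol) | Oc1cc(O)cc(O)c1 | starting material
3 | 3,5-dihydroxyphenyl 3,4,5-tris(benzyloxy)benzoate | O=C(Oc1cc(O)cc(O)c1)c1cc(OCc2ccccc2)c(OCc2ccccc2)c(OCc2ccccc2)c1 | intermediate
4 | 3,4,5-tris(benzyloxy)benzaldehyde | O=Cc1cc(OCc2ccccc2)c(OCc2ccccc2)c(OCc2ccccc2)c1 | starting material
5 | ethyl ethoxyacetate | CCOCC(=O)OCC | starting material
6 | ethyl (Z)-2-ethoxy-3-[3,4,5-tris(benzyloxy)phenyl]prop-2-enoate | CCO/C(C(=O)OCC)=C\c1cc(OCc2ccccc2)c(OCc2ccccc2)c(OCc2ccccc2)c1 | intermediate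
7 | (Z)-2-ethoxy-3-[3,4,5-tris(benzyloxy)phenyl]prop-2-en-1-ol | CCO/C(CO)=C\c1cc(OCc2ccccc2)c(OCc2ccccc2)c(OCc2ccccc2)c1 | intermediate
8 | (Z)-2-ethoxy-3-[3,4,5-tris(benzyloxy)phenyl]prop-2-enal | CCO/C(C=O)=C\c1cc(OCc2ccccc2)c(OCc2ccccc2)c(OCc2ccccc2)c1 | intermediate
9 | (±)-4-{(Z)-1-ethoxy-2-[3,4,5-tris(benzyloxy)phenyl]ethenyl}-5-hydroxy-2-phenyl-4H-1,3,2-benzodioxaborinin-7-yl 3,4,5-tris(benzyloxy)benzoate (not isolated) | CCO/C(=C\c1cc(OCc2ccccc2)c(OCc2ccccc2)c(OCc2ccccc2)c1)C1OB(c2ccccc2)Oc2cc(OC(=O)c3cc(OCc4ccccc4)c(OCc4ccccc4)c(OCc4ccccc4)c3)cc(O)c12 | intermediate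
10 | ortho-quinone methide, 4-{(Z)-2-ethoxy-3-[3,4,5-tris(benzyloxy)phenyl]prop-2-enylidene}-5-hydroxy-3-oxocyclohexa-1,5-dien-1-yl 3,4,5-tris(benzyloxy)benzoate; the exocyclic C4a=C4 geometry is immaterial because proton shift between O5 and O8a interconverts both forms (not isolated) | O=C1C=C(OC(=O)c2cc(OCc3ccccc3)c(OCc3ccccc3)c(OCc3ccccc3)c2)C=C(O)C1=CC(/OCC)=C/c1cc(OCc2ccccc2)c(OCc2ccccc2)c(OCc2ccccc2)c1 | intermediate
11 | (±)-3-ethoxy-5-hydroxy-2-[3,4,5-tris(benzyloxy)phenyl]-2H-chromen-7-yl 3,4,5-tris(benzyloxy)benzoate (racemic at C2) | CCOC1=Cc2c(O)cc(OC(=O)c3cc(OCc4ccccc4)c(OCc4ccccc4)c(OCc4ccccc4)c3)cc2OC1c1cc(OCc2ccccc2)c(OCc2ccccc2)c(OCc2ccccc2)c1 | intermediate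
12 | (±)-5-hydroxy-3-oxo-2-[3,4,5-tris(benzyloxy)phenyl]chroman-7-yl 3,4,5-tris(benzyloxy)benzoate (flavan-3-one, racemic and labile at C2) | O=C1Cc2c(O)cc(OC(=O)c3cc(OCc4ccccc4)c(OCc4ccccc4)c(OCc4ccccc4)c3)cc2OC1c1cc(OCc2ccccc2)c(OCc2ccccc2)c(OCc2ccccc2)c1 | intermediate
13 | (2R,3R)-3,5-dihydroxy-2-[3,4,5-tris(benzyloxy)phenyl]chroman-7-yl 3,4,5-tris(benzyloxy)benzoate (2,3-cis) | O=C(Oc1cc(O)c2c(c1)O[C@H](c1cc(OCc3ccccc3)c(OCc3ccccc3)c(OCc3ccccc3)c1)[C@H](O)C2)c1cc(OCc2ccccc2)c(OCc2ccccc2)c(OCc2ccccc2)c1 | intermediate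
14 | (−)-epigallocatechin 7-O-gallate, (2R,3R)-3,5-dihydroxy-2-(3,4,5-trihydroxyphenyl)chroman-7-yl 3,4,5-trihydroxybenzoate | O=C(Oc1cc(O)c2c(c1)O[C@H](c1cc(O)c(O)c(O)c1)[C@H](O)C2)c1cc(O)c(O)c(O)c1 | target

Total step count: 8. Longest linear sequence: 7 (steps 2 to 8, from 4).

**Steps most likely to fail**

Step 7 (the step that bears the label).
- What may go wrong: racemisation of C2 slower than reduction, poor discrimination of the two ketone enantiomers by the catalyst, or air oxidation of the enolisable ketone. Any of these would lower the enantiomeric purity of the alcohol.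
- The fallback uses known chemistry, sets out from 4 and 3 and comes back at 13. It takes both configurations from a Sharpless kinetic resolution.
- Addition of CH2=CHMgBr to 4 (THF, 0 °C) gives racemic 1-[3,4,5-tris(benzyloxy)phenyl]prop-2-en-1-ol F1.
- Epoxidation with Ti(OiPr)4, L-(+)-DIPT and tBuOOH (0.6 equiv; 4 Å sieves, CH2Cl2, −20 °C) converts the fast-reacting (R)-enantiomer into the erythro epoxy alcohol (S)-[(R)-oxiran-2-yl][3,4,5-tris(benzyloxy)phenyl]methanol F2. The slow enantiomer of F1 stays behind and is removed by chromatography.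
- Mitsunobu etherification of F2 with an excess of 3 (PPh3, DIAD, THF, 0 °C) inverts the carbinol carbon. It gives 3-hydroxy-5-{(R)-[(R)-oxiran-2-yl][3,4,5-tris(benzyloxy)phenyl]methoxy}phenyl 3,4,5-tris(benzyloxy)benzoate F3.
- A 6-endo epoxide–arene Friedel–Crafts cyclisation follows, of the kind known for aryl glycidyl ethers giving chroman-3-ols ((CF3)2CHOH, rt, or cat. AuCl3/AgOTf, CH2Cl2). It joins the terminal epoxide carbon to the ring carbon between the ether and the hydroxyl and gives 13.

Step 5.
- What may go wrong: attack at a ring carbon next to the aroyloxy group, conjugate instead of carbonyl addition, a second annulation at the remaining phenol, or hydrolysis of the enol ether by the water released.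
- The fallback sets out from 3 and 8 and comes back at 12. It replaces the neutral pericyclic annulation by an acid-promoted oxidative benzopyrylium synthesis, in which the aromatic cation is the thermodynamic sink and can be purified by precipitation.
- Compounds 3 and 8 are condensed in HCl-saturated EtOAc–AcOH in the presence of chloranil (0 °C to rt). This gives 3-ethoxy-5-hydroxy-2-[3,4,5-tris(benzyloxy)phenyl]-7-{[3,4,5-tris(benzyloxy)benzoyl]oxy}chromenylium chloride F4.
- NaBH4 (THF, 0 °C) adds hydride at C4 to give 3-ethoxy-5-hydroxy-2-[3,4,5-tris(benzyloxy)phenyl]-4H-chromen-7-yl 3,4,5-tris(benzyloxy)benzoate F5. Any C2 adduct is 11 itself.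
- Both are enol ethers of the same ketone and are hydrolysed to 12 under the conditions of step 6.

Step 6.
- What may go wrong: acid-induced ring opening or disproportionation of the 2H-chromene, and oxidation of the flavan-3-one during the aqueous acid treatment.
- The fallback sets out from 4, uses 3 and comes back at 12. The C3 oxygen is carried as a silyl enol ether, so that the ketone is released by buffered fluoride instead of acid.
- Horner–Wadsworth–Emmons olefination of 4 with methyl 2-[(tert-butyldimethylsilyl)oxy]-2-(dimethoxyphosphoryl)acetate (LiN(SiMe3)2, THF, −78 °C) gives methyl (Z)-2-[(tert-butyldimethylsilyl)oxy]-3-[3,4,5-tris(benzyloxy)phenyl]prop-2-enoate F6.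
- iBu2AlH reduction gives (Z)-2-[(tert-butyldimethylsilyl)oxy]-3-[3,4,5-tris(benzyloxy)phenyl]prop-2-en-1-ol F7.
- MnO2 oxidation gives (Z)-2-[(tert-butyldimethylsilyl)oxy]-3-[3,4,5-tris(benzyloxy)phenyl]prop-2-enal F8.
- Annulation with 3 as in step 5 gives (±)-3-[(tert-butyldimethylsilyl)oxy]-5-hydroxy-2-[3,4,5-tris(benzyloxy)phenyl]-2H-chromen-7-yl 3,4,5-tris(benzyloxy)benzoate F9.
- Et3N·3HF (THF, 0 °C) then gives 12.

**Further compounds**
F1 | step 7 | (±)-1-[3,4,5-tris(benzyloxy)phenyl]prop-2-en-1-ol | C=CC(O)c1cc(OCc2ccccc2)c(OCc2ccccc2)c(OCc2ccccc2)c1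
F2 | step 7 | (S)-[(R)-oxiran-2-yl][3,4,5-tris(benzyloxy)phenyl]methanol | O[C@@H](c1cc(OCc2ccccc2)c(OCc2ccccc2)c(OCc2ccccc2)c1)[C@H]1CO1
F3 | step 7 | 3-hydroxy-5-{(R)-[(R)-oxiran-2-yl][3,4,5-tris(benzyloxy)phenyl]methoxy}phenyl 3,4,5-tris(benzyloxy)benzoate | O=C(Oc1cc(O)cc(O[C@H](c2cc(OCc3ccccc3)c(OCc3ccccc3)c(OCc3ccccc3)c2)[C@H]2CO2)c1)c1cc(OCc2ccccc2)c(OCc2ccccc2)c(OCc2ccccc2)c1
F4 | step 5 | 3-ethoxy-5-hydroxy-2-[3,4,5-tris(benzyloxy)phenyl]-7-{[3,4,5-tris(benzyloxy)benzoyl]oxy}chromenylium chloride | [Cl-].CCOc1cc2c(O)cc(OC(=O)c3cc(OCc4ccccc4)c(OCc4ccccc4)c(OCc4ccccc4)c3)cc2[o+]c1-c1cc(OCc2ccccc2)c(OCc2ccccc2)c(OCc2ccccc2)c1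
F5 | step 5 | 3-ethoxy-5-hydroxy-2-[3,4,5-tris(benzyloxy)phenyl]-4H-chromen-7-yl 3,4,5-tris(benzyloxy)benzoate | CCOC1=C(c2cc(OCc3ccccc3)c(OCc3ccccc3)c(OCc3ccccc3)c2)Oc2cc(OC(=O)c3cc(OCc4ccccc4)c(OCc4ccccc4)c(OCc4ccccc4)c3)cc(O)c2C1
F6 | step 6 | methyl (Z)-2-[(tert-butyldimethylsilyl)oxy]-3-[3,4,5-tris(benzyloxy)phenyl]prop-2-enoate | CC(C)(C)[Si](C)(C)O/C(C(=O)OC)=C\c1cc(OCc2ccccc2)c(OCc2ccccc2)c(OCc2ccccc2)c1
F7 | step 6 | (Z)-2-[(tert-butyldimethylsilyl)oxy]-3-[3,4,5-tris(benzyloxy)phenyl]prop-2-en-1-ol | CC(C)(C)[Si](C)(C)O/C(CO)=C\c1cc(OCc2ccccc2)c(OCc2ccccc2)c(OCc2ccccc2)c1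
F8 | step 6 | (Z)-2-[(tert-butyldimethylsilyl)oxy]-3-[3,4,5-tris(benzyloxy)phenyl]prop-2-enal | CC(C)(C)[Si](C)(C)O/C(C=O)=C\c1cc(OCc2ccccc2)c(OCc2ccccc2)c(OCc2ccccc2)c1
F9 | step 6 | (±)-3-[(tert-butyldimethylsilyl)oxy]-5-hydroxy-2-[3,4,5-tris(benzyloxy)phenyl]-2H-chromen-7-yl 3,4,5-tris(benzyloxy)benzoate | CC(C)(C)[Si](C)(C)OC1=Cc2c(O)cc(OC(=O)c3cc(OCc4ccccc4)c(OCc4ccccc4)c(OCc4ccccc4)c3)cc2OC1c1cc(OCc2ccccc2)c(OCc2ccccc2)c(OCc2ccccc2)c1
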